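The route rests on making the C4–O bond of the oxane (ring O–C15–C1–C2–C3–C4) last, across a finished 14-membered carbocycle. Mild acid lets the C15 hydroxyl open a trans-3,4-epoxide at its tertiary carbon C4: one operation closes the bridging ring, sets C4 by inversion and frees the C3 hydroxyl for acetylation. The step exploits the tertiary C4 and the fact that endo opening places C5 and C14 cis on the oxane, the arrangement the C5–C14 chain spans without strain. Its precursor is (1R,3R,4R,7R,11E)-3,4-epoxycembra-8(19),11-dien-15-ol carrying a silyl ether at C7, built from (R)-limonene by sulfone macrocyclisation.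

Key step: step 21

Remark: cembrane numbering is used (ring C1–C14; C15 = carbinol carbon on C1; C18 = methyl on C4; C19 = exocyclic methylene on C8; C20 = methyl on C12); the carbinol centre made in step 4 and the C10 centre made in step 17 are assumed to form without control, which is harmless because both are erased later.

Step 1
Reactants: 1 (R)-(+)-limonene
Product: 3 (R)-α-terpineol, via organomercurial adduct 2 (not isolated)
Conditions: Hg(OAc)2 (1.0 equiv), THF–H2O (1:1), rt, 15 min; then 3 M NaOH, NaBH4, 0 °C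
Reagents that add atoms: mercury diacetate CC(=O)O[Hg]OC(C)=O (for 2); water O
Why: Oxymercuration–demercuration (Markovnikov hydration) should take place at the more accessible 1,1-disubstituted isopropenyl alkene in preference to the ring alkene, and the existing stereocentre is not touched.

Step 2
Reactants: 3 (R)-α-terpineol
Product: 4 triethylsilyl ether of (R)-α-terpineol
Conditions: Et3SiOTf (1.3 equiv), 2,6-lutidine (2 equiv), CH2Cl2, −78 to 0 °C
Reagents that add atoms: triethylsilyl trifluoromethanesulfonate CC[Si](CC)(CC)OS(=O)(=O)C(F)(F)F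
Why: Silylation of a tertiary alcohol with a silyl triflate and a hindered base is routine, and the ether masks the C15 hydroxyl that would otherwise form a lactol in step 3 and an alkoxide in the later basic steps.

Step 3
Reactants: 4 triethylsilyl ether of (R)-α-terpineol
Product: 6 (3R)-6-oxo-3-[2-(triethylsilyloxy)propan-2-yl]heptanal, via methoxy hydroperoxide 5 (not isolated)
Conditions: O3, CH2Cl2–MeOH (4:1), NaHCO3, −78 °C; then Me2S, −78 °C to rt
Reagents that add atoms: ozone [O-][O+]=O; methanol CO (for 5)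
Why: Ozonolysis with reductive work-up cleaves the only alkene to the C12 methyl ketone and the C3 aldehyde, and the stereocentre (future C1) is β to the aldehyde and cannot epimerise.

Step 4
Reactants: 6 (3R)-6-oxo-3-[2-(triethylsilyloxy)propan-2-yl]heptanal; 7 2-bromopropene
Product: 8 (5R)-7-hydroxy-8-methyl-5-[2-(triethylsilyloxy)propan-2-yl]non-8-en-2-one (both C7 epimers)
Conditions: CrCl2 (4 equiv), NiCl2 (2 mol %), DMF, rt
Reagents that add atoms: none
Why: The Nozaki–Hiyama–Kishi reaction adds the isopropenyl group to the aldehyde only and leaves the methyl ketone untouched; the new carbinol centre is uncontrolled and is destroyed in step 6.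

Step 5
Reactants: 8 (5R)-7-hydroxy-8-methyl-5-[2-(triethylsilyloxy)propan-2-yl]non-8-en-2-one; 9 tert-butyl diethylphosphonoacetate
Product: 10 tert-butyl (2E,6R)-8-hydroxy-3,9-dimethyl-6-[2-(triethylsilyloxy)propan-2-yl]deca-2,9-dienoate (both C8 epimers)
Conditions: 9 (1.5 equiv), NaH (2.6 equiv), THF, 0 to 45 °C
Reagents that add atoms: none
Why: Horner–Wadsworth–Emmons olefination of the methyl ketone should favour the E enoate (C11=C12) because the longer chain avoids the ester group; the free hydroxyl rides along as its sodium alkoxide and the minor Z isomer is to be removed by chromatography after step 6.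

Step 6
Reactants: 10 tert-butyl (2E,6R)-8-hydroxy-3,9-dimethyl-6-[2-(triethylsilyloxy)propan-2-yl]deca-2,9-dienoate; 11 triethyl orthoacetate
Product: 12 1-tert-butyl 12-ethyl (2E,6R,8E)-3,9-dimethyl-6-[2-(triethylsilyloxy)propan-2-yl]dodeca-2,8-dienedioate
Conditions: 11 (8 equiv), EtCO2H (5 mol %), 135 °C, EtOH distilled off
Reagents that add atoms: none
Why: The Johnson–Claisen rearrangement, through a chair transition state with the C2 substituent equatorial, should give the E trisubstituted C3=C4 alkene and adds C6 and C7 in the same operation.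

Step 7
Reactants: 12 1-tert-butyl 12-ethyl (2E,6R,8E)-3,9-dimethyl-6-[2-(triethylsilyloxy)propan-2-yl]dodeca-2,8-dienedioate
Product: 13 tert-butyl (2E,6R,8E)-12-[methoxy(methyl)amino]-3,9-dimethyl-12-oxo-6-[2-(triethylsilyloxy)propan-2-yl]dodeca-2,8-dienoate
Conditions: MeNH(OMe)·HCl (2 equiv), i-PrMgCl (4 equiv), THF, −20 °C
Reagents that add atoms: N,O-dimethylhydroxylamine hydrochloride CNOC.Cl
Why: Weinreb amide formation with the magnesium amide should convert the saturated ethyl ester only, because the hindered conjugated tert-butyl ester is far less electrophilic.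

Step 8
Reactants: 14 2,3-dibromopropene; 15 4-methoxybenzyl alcohol
Product: 16 2-bromoallyl 4-methoxybenzyl ether
Conditions: NaH, THF–DMF, 0 °C to rt
Reagents that add atoms: none
Why: In this Williamson ether synthesis the alkoxide displaces the allylic bromide while the vinylic bromide is inert.

Step 9
Reactants: 16 2-bromoallyl 4-methoxybenzyl ether; 13 tert-butyl (2E,6R,8E)-12-[methoxy(methyl)amino]-3,9-dimethyl-12-oxo-6-[2-(triethylsilyloxy)propan-2-yl]dodeca-2,8-dienoate
Product: 18 tert-butyl (1R,3E,11E)-9-[(4-methoxybenzyl)oxy]-7-oxo-15-(triethylsilyloxy)-9,10-secocembra-3,8(19),11-trien-10-oate, via vinyllithium 17 (not isolated)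
Conditions: 16 (1.5 equiv), t-BuLi (3.0 equiv), Et2O, −78 °C; then 13, −78 °C; aq. NH4Cl
Reagents that add atoms: tert-butyllithium [Li]C(C)(C)C (for 17)
Why: Bromine–lithium exchange followed by acylation of the vinyllithium with the Weinreb amide should stop at the ketone because the chelated tetrahedral adduct survives until the quench, and the tert-butyl enoate is expected to be inert at −78 °C.

Step 10
Reactants: 18 tert-butyl (1R,3E,11E)-9-[(4-methoxybenzyl)oxy]-7-oxo-15-(triethylsilyloxy)-9,10-secocembra-3,8(19),11-trien-10-oate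
Product: 19 tert-butyl (1R,7R,3E,11E)-7-hydroxy-9-[(4-methoxybenzyl)oxy]-15-(triethylsilyloxy)-9,10-secocembra-3,8(19),11-trien-10-oate
Conditions: (S)-2-methyl-CBS-oxazaborolidine (0.2 equiv), catecholborane (1.8 equiv), toluene, −78 °C
Reagents that add atoms: none
Why: In this Corey–Bakshi–Shibata reduction the α-branched alkenyl group acts as the large substituent, so the (S)-catalyst should deliver hydride to the face that gives the 7R alcohol, and catecholborane does not hydroborate the alkenes at this temperature.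

Step 11
Reactants: 19 tert-butyl (1R,7R,3E,11E)-7-hydroxy-9-[(4-methoxybenzyl)oxy]-15-(triethylsilyloxy)-9,10-secocembra-3,8(19),11-trien-10-oate
Product: 20 tert-butyl (1R,7R,3E,11E)-9-[(4-methoxybenzyl)oxy]-7,15-bis(triethylsilyloxy)-9,10-secocembra-3,8(19),11-trien-10-oate
Conditions: Et3SiCl, imidazole, DMAP (cat.), CH2Cl2, 0 °C to rt
Reagents that add atoms: chlorotriethylsilane CC[Si](Cl)(CC)CC
Why: Standard silylation of a secondary allylic alcohol protects C7–OH through the halogenation, epoxidation and carbanion steps with the same group as C15–OH, so that both can be removed together later.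

Step 12
Reactants: 20 tert-butyl (1R,7R,3E,11E)-9-[(4-methoxybenzyl)oxy]-7,15-bis(triethylsilyloxy)-9,10-secocembra-3,8(19),11-trien-10-oate
Product: 21 (1R,7R,3E,11E)-9-[(4-methoxybenzyl)oxy]-7,15-bis(triethylsilyloxy)-9,10-secocembra-3,8(19),11-trien-10-ol
Conditions: i-Bu2AlH (3 equiv), CH2Cl2, −78 to 0 °C; aq. potassium sodium tartrate (KNaC4H4O6)
Reagents that add atoms: none
Why: Hydride reduction of an α,β-unsaturated ester with i-Bu2AlH gives the allylic alcohol by 1,2-reduction without touching the alkene geometry, the ethers or the silyl groups.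

Step 13
Reactants: 21 (1R,7R,3E,11E)-9-[(4-methoxybenzyl)oxy]-7,15-bis(triethylsilyloxy)-9,10-secocembra-3,8(19),11-trien-10-ol
Product: 23 (1R,7R,3E,11E)-9-[(4-methoxybenzyl)oxy]-10-(phenylsulfonyl)-7,15-bis(triethylsilyloxy)-9,10-secocembra-3,8(19),11-triene, via allylic bromide 22 (not isolated)
Conditions: CBr4, PPh3, 2,6-lutidine, CH2Cl2, 0 °C; then PhSO2Na, DMF, rt
Reagents that add atoms: carbon tetrabromide BrC(Br)(Br)Br (for 22); sodium benzenesulfinate [Na+].[O-]S(=O)c1ccccc1
Why: An Appel bromination of the primary allylic alcohol followed by S-alkylation of the sulfinate at the primary carbon should give the allylic sulfone with the C11=C12 geometry intact.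

Step 14
Reactants: 23 (1R,7R,3E,11E)-9-[(4-methoxybenzyl)oxy]-10-(phenylsulfonyl)-7,15-bis(triethylsilyloxy)-9,10-secocembra-3,8(19),11-triene
Product: 24 (1R,7R,3E,11E)-10-(phenylsulfonyl)-7,15-bis(triethylsilyloxy)-9,10-secocembra-3,8(19),11-trien-9-ol
Conditions: DDQ (1.3 equiv), CH2Cl2–pH 7 phosphate buffer (10:1), 0 °C
Reagents that add atoms: none
Why: Oxidative cleavage of the 4-methoxybenzyl ether by DDQ is selective for the electron-rich benzyl ether and leaves silyl ethers, sulfone and alkenes alone.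

Step 15
Reactants: 24 (1R,7R,3E,11E)-10-(phenylsulfonyl)-7,15-bis(triethylsilyloxy)-9,10-secocembra-3,8(19),11-trien-9-ol
Product: 25 (1R,3R,4R,7R,11E)-3,4-epoxy-10-(phenylsulfonyl)-7,15-bis(triethylsilyloxy)-9,10-secocembra-8(19),11-dien-9-ol
Conditions: Shi ketone (1,2:4,5-di-O-isopropylidene-β-D-erythro-2,3-hexodiulo-2,6-pyranose, 0.3 equiv), KHSO5 (as 2KHSO5·KHSO4·K2SO4), K2CO3, Bu4NHSO4, Na2B4O7/Na2EDTA buffer, MeCN–CH2(OMe)2–H2O, 0 °C
Reagents that add atoms: potassium peroxymonosulfate (KHSO5) [K+].[O-]S(=O)(=O)OO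
Why: In the Shi epoxidation the dioxirane of the D-fructose-derived ketone should attack only the electron-rich C3=C4 alkene (C11=C12 is deactivated by the allylic sulfone and the 1,1-disubstituted C8=C19 by two allylic oxygens) and, through the spiro transition state, from the face that gives the (3R,4R)-epoxide under catalyst control.

Step 16
Reactants: 25 (1R,3R,4R,7R,11E)-3,4-epoxy-10-(phenylsulfonyl)-7,15-bis(triethylsilyloxy)-9,10-secocembra-8(19),11-dien-9-ol
Product: 27 (1R,3R,4R,7R,11E)-9-bromo-3,4-epoxy-10-(phenylsulfonyl)-7,15-bis(triethylsilyloxy)-9,10-secocembra-8(19),11-diene, via allylic mesylate 26 (not isolated)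
Conditions: MsCl, Et3N, THF, −40 °C; then LiBr, THF, −40 to 0 °C
Reagents that add atoms: methanesulfonyl chloride CS(=O)(=O)Cl (for 26); lithium bromide [Li+].[Br-]
Why: Mesylation and bromide displacement convert the primary allylic alcohol under non-acidic conditions that a trisubstituted epoxide tolerates, and direct and allylic displacement lead to the same bromide because the 2-substituted allyl unit is symmetric.

Step 17
Reactants: 27 (1R,3R,4R,7R,11E)-9-bromo-3,4-epoxy-10-(phenylsulfonyl)-7,15-bis(triethylsilyloxy)-9,10-secocembra-8(19),11-diene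
Product: 28 (1R,3R,4R,7R,11E)-3,4-epoxy-10-(phenylsulfonyl)-7,15-bis(triethylsilyloxy)cembra-8(19),11-diene (both C10 epimers)
Conditions: LiN(SiMe3)2 (2.5 equiv), THF, 0 °C, 27 added over 6 h (final 1 mM)
Reagents that add atoms: none
Why: Intramolecular alkylation of the sulfonyl-stabilised allyl anion at C10 by the C9 allylic bromide under high dilution is an established way to close 14-membered terpenoid rings, and the hindered amide base is not expected to attack the epoxide at 0 °C.

Step 18
Reactants: 28 (1R,3R,4R,7R,11E)-3,4-epoxy-10-(phenylsulfonyl)-7,15-bis(triethylsilyloxy)cembra-8(19),11-diene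
Product: 29 (1R,3R,4R,7R,11E)-3,4-epoxy-7,15-bis(triethylsilyloxy)cembra-8(19),11-diene
Conditions: PdCl2(dppp) (10 mol %; dppp = 1,3-bis(diphenylphosphino)propane), LiBHEt3 (2.2 equiv, slow addition), THF, −20 to 0 °C
Reagents that add atoms: none
Why: In this palladium-catalysed reductive desulfonylation the zerovalent palladium formed in situ inserts into the allylic C10–S bond and hydride is delivered to the less substituted C10 terminus, which keeps C11=C12 in place and E, while the hindered epoxide is expected to survive the short cold exposure to the borohydride.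

Step 19
Reactants: 29 (1R,3R,4R,7R,11E)-3,4-epoxy-7,15-bis(triethylsilyloxy)cembra-8(19),11-diene
Product: 30 (1R,3R,4R,7R,11E)-3,4-epoxycembra-8(19),11-diene-7,15-diol
Conditions: Bu4NF (3 equiv), THF, 0 °C to rt
Reagents that add atoms: none
Why: Fluoride-mediated desilylation removes both triethylsilyl ethers under non-acidic conditions in which epoxy alcohols of this kind are normally stable.

Step 20
Reactants: 30 (1R,3R,4R,7R,11E)-3,4-epoxycembra-8(19),11-diene-7,15-diol
Product: 31 (1R,3R,4R,7R,11E)-7-(tert-butyldimethylsilyloxy)-3,4-epoxycembra-8(19),11-dien-15-ol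
Conditions: t-BuMe2SiCl (1.3 equiv), imidazole, DMF, 0 °C to rt
Reagents that add atoms: tert-butyldimethylsilyl chloride CC(C)(C)[Si](C)(C)Cl
Why: Silylation with a silyl chloride and imidazole discriminates the secondary allylic C7 hydroxyl from the tertiary C15 hydroxyl, which does not react under these conditions.

Step 21
Reactants: 31 (1R,3R,4R,7R,11E)-7-(tert-butyldimethylsilyloxy)-3,4-epoxycembra-8(19),11-dien-15-ol
Product: 32 (1R,3R,4S,7R,11E)-7-(tert-butyldimethylsilyloxy)-4,15-epoxycembra-8(19),11-dien-3-ol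
Conditions: (±)-camphor-10-sulfonic acid (0.1 equiv), CH2Cl2, −20 to 0 °C; then Et3N
Reagents that add atoms: none
Why: Protonation of the epoxide oxygen loosens the C4–O bond, where positive charge is best stabilised because C4 is tertiary, and the C15 hydroxyl attacks C4 from the side opposite the leaving oxygen, followed by proton loss. The closest known reaction type is the acid-catalysed cyclisation of trisubstituted epoxides that carry a tertiary hydroxyl two carbons away, which delivers hydroxy oxanes (2-hydroxy-1,8-cineole from α-terpineol oxide, pyranoid linalool oxides). The oxane O–C15–C1–C2–C3–C4 closes in the 6-endo-tet mode. C4 becomes S by inversion of the reagent-set 4R epoxide carbon, whereas C3 keeps its oxygen and its R configuration, so the anti C3–O/C4–O pair of the target results. The step needs attack at C4 and not 5-exo attack at C3: the tertiary character of C4 favours it electronically, and only the endo path places C5 and C14 cis on the new ring, whereas attack at C3 would oblige the C4–C14 chain to bridge an oxolane trans-1,3. Competing nucleophiles are excluded because the C7 hydroxyl is silylated and the medium is aprotic and free of nucleophilic counter-ions.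

Step 22
Reactants: 32 (1R,3R,4S,7R,11E)-7-(tert-butyldimethylsilyloxy)-4,15-epoxycembra-8(19),11-dien-3-ol
Product: 33 (1R,3R,4S,7R,11E)-7-(tert-butyldimethylsilyloxy)-4,15-epoxycembra-8(19),11-dien-3-yl acetate
Conditions: Ac2O, DMAP (cat.), pyridine, rt
Reagents that add atoms: acetic anhydride CC(=O)OC(C)=O
Why: DMAP-catalysed acylation esterifies the only free hydroxyl, the hindered secondary C3–OH, without affecting any stereocentre.

Step 23
Reactants: 33 (1R,3R,4S,7R,11E)-7-(tert-butyldimethylsilyloxy)-4,15-epoxycembra-8(19),11-dien-3-yl acetate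
Product: 34 (1R,3R,4S,7R,11E)-4,15-epoxy-7-hydroxycembra-8(19),11-dien-3-yl acetate (CNP0202897.1)
Conditions: Bu4NF, AcOH (1:1), THF, rt
Reagents that add atoms: none
Why: Buffered fluoride cleaves the C7 silyl ether, and the remote C3 acetate is expected neither to hydrolyse nor to migrate.

Compound list
1 | (R)-(+)-limonene | CC1=CC[C@@H](CC1)C(C)=C | starting material
2 | [2-hydroxy-2-((1R)-4-methylcyclohex-3-en-1-yl)propyl]mercury acetate (carbinol epimers) | CC1=CC[C@@H](CC1)C(C)(O)C[Hg]OC(C)=O | intermediate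
3 | (R)-α-terpineol, 2-[(1R)-4-methylcyclohex-3-en-1-yl]propan-2-ol | CC1=CC[C@@H](CC1)C(C)(C)O | intermediate
4 | triethyl({2-[(1R)-4-methylcyclohex-3-en-1-yl]propan-2-yl}oxy)silane | CC1=CC[C@@H](CC1)C(C)(C)O[Si](CC)(CC)CC | intermediate
5 | (3R)-6-hydroperoxy-6-methoxy-3-[2-(triethylsilyloxy)propan-2-yl]heptanal (C6 epimers) | O=CC[C@@H](CCC(C)(OC)OO)C(C)(C)O[Si](CC)(CC)CC | intermediate
6 | (3R)-6-oxo-3-[2-(triethylsilyloxy)propan-2-yl]heptanal | O=CC[C@@H](CCC(C)=O)C(C)(C)O[Si](CC)(CC)CC | intermediate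
7 | 2-bromopropene | CC(Br)=C | starting material
8 | (5R)-7-hydroxy-8-methyl-5-[2-(triethylsilyloxy)propan-2-yl]non-8-en-2-one (C7 epimers) | C=C(C)C(O)C[C@@H](CCC(C)=O)C(C)(C)O[Si](CC)(CC)CC | intermediate
9 | tert-butyl diethylphosphonoacetate | CCOP(=O)(CC(=O)OC(C)(C)C)OCC | starting material
10 | tert-butyl (2E,6R)-8-hydroxy-3,9-dimethyl-6-[2-(triethylsilyloxy)propan-2-yl]deca-2,9-dienoate (C8 epimers) | C=C(C)C(O)C[C@@H](CC/C(C)=C/C(=O)OC(C)(C)C)C(C)(C)O[Si](CC)(CC)CC | intermediate
11 | triethyl orthoacetate | CCOC(C)(OCC)OCC | starting material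
12 | 1-tert-butyl 12-ethyl (2E,6R,8E)-3,9-dimethyl-6-[2-(triethylsilyloxy)propan-2-yl]dodeca-2,8-dienedioate | CCOC(=O)CC/C(C)=C/C[C@@H](CC/C(C)=C/C(=O)OC(C)(C)C)C(C)(C)O[Si](CC)(CC)CC | intermediate
13 | tert-butyl (2E,6R,8E)-12-[methoxy(methyl)amino]-3,9-dimethyl-12-oxo-6-[2-(triethylsilyloxy)propan-2-yl]dodeca-2,8-dienoate | CON(C)C(=O)CC/C(C)=C/C[C@@H](CC/C(C)=C/C(=O)OC(C)(C)C)C(C)(C)O[Si](CC)(CC)CC | intermediate
14 | 2,3-dibromopropene | C=C(Br)CBr | starting material
15 | 4-methoxybenzyl alcohol | COc1ccc(CO)cc1 | starting material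
16 | 2-bromoallyl 4-methoxybenzyl ether, 1-{[(2-bromoprop-2-en-1-yl)oxy]methyl}-4-methoxybenzene | C=C(Br)COCc1ccc(OC)cc1 | intermediate
17 | {3-[(4-methoxybenzyl)oxy]prop-1-en-2-yl}lithium | [Li]C(=C)COCc1ccc(OC)cc1 | intermediate
18 | tert-butyl (1R,3E,11E)-9-[(4-methoxybenzyl)oxy]-7-oxo-15-(triethylsilyloxy)-9,10-secocembra-3,8(19),11-trien-10-oate | C=C(COCc1ccc(OC)cc1)C(=O)CC/C(C)=C/C[C@@H](CC/C(C)=C/C(=O)OC(C)(C)C)C(C)(C)O[Si](CC)(CC)CC | intermediate
19 | tert-butyl (1R,7R,3E,11E)-7-hydroxy-9-[(4-methoxybenzyl)oxy]-15-(triethylsilyloxy)-9,10-secocembra-3,8(19),11-trien-10-oate | C=C(COCc1ccc(OC)cc1)[C@H](O)CC/C(C)=C/C[C@@H](CC/C(C)=C/C(=O)OC(C)(C)C)C(C)(C)O[Si](CC)(CC)CC | intermediate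
20 | tert-butyl (1R,7R,3E,11E)-9-[(4-methoxybenzyl)oxy]-7,15-bis(triethylsilyloxy)-9,10-secocembra-3,8(19),11-trien-10-oate | C=C(COCc1ccc(OC)cc1)[C@H](O[Si](CC)(CC)CC)CC/C(C)=C/C[C@@H](CC/C(C)=C/C(=O)OC(C)(C)C)C(C)(C)O[Si](CC)(CC)CC | intermediate
21 | (1R,7R,3E,11E)-9-[(4-methoxybenzyl)oxy]-7,15-bis(triethylsilyloxy)-9,10-secocembra-3,8(19),11-trien-10-ol | C=C(COCc1ccc(OC)cc1)[C@H](O[Si](CC)(CC)CC)CC/C(C)=C/C[C@@H](CC/C(C)=C/CO)C(C)(C)O[Si](CC)(CC)CC | intermediate
22 | (1R,7R,3E,11E)-10-bromo-9-[(4-methoxybenzyl)oxy]-7,15-bis(triethylsilyloxy)-9,10-secocembra-3,8(19),11-triene | C=C(COCc1ccc(OC)cc1)[C@H](O[Si](CC)(CC)CC)CC/C(C)=C/C[C@@H](CC/C(C)=C/CBr)C(C)(C)O[Si](CC)(CC)CC | intermediate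
23 | (1R,7R,3E,11E)-9-[(4-methoxybenzyl)oxy]-10-(phenylsulfonyl)-7,15-bis(triethylsilyloxy)-9,10-secocembra-3,8(19),11-triene | C=C(COCc1ccc(OC)cc1)[C@H](O[Si](CC)(CC)CC)CC/C(C)=C/C[C@@H](CC/C(C)=C/CS(=O)(=O)c1ccccc1)C(C)(C)O[Si](CC)(CC)CC | intermediate
24 | (1R,7R,3E,11E)-10-(phenylsulfonyl)-7,15-bis(triethylsilyloxy)-9,10-secocembra-3,8(19),11-trien-9-ol | C=C(CO)[C@H](O[Si](CC)(CC)CC)CC/C(C)=C/C[C@@H](CC/C(C)=C/CS(=O)(=O)c1ccccc1)C(C)(C)O[Si](CC)(CC)CC | intermediate
25 | (1R,3R,4R,7R,11E)-3,4-epoxy-10-(phenylsulfonyl)-7,15-bis(triethylsilyloxy)-9,10-secocembra-8(19),11-dien-9-ol | C=C(CO)[C@H](O[Si](CC)(CC)CC)CC[C@@]1(C)O[C@@H]1C[C@@H](CC/C(C)=C/CS(=O)(=O)c1ccccc1)C(C)(C)O[Si](CC)(CC)CC | intermediate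
26 | (1R,3R,4R,7R,11E)-3,4-epoxy-10-(phenylsulfonyl)-7,15-bis(triethylsilyloxy)-9,10-secocembra-8(19),11-dien-9-yl methanesulfonate | C=C(COS(C)(=O)=O)[C@H](O[Si](CC)(CC)CC)CC[C@@]1(C)O[C@@H]1C[C@@H](CC/C(C)=C/CS(=O)(=O)c1ccccc1)C(C)(C)O[Si](CC)(CC)CC | intermediate
27 | (1R,3R,4R,7R,11E)-9-bromo-3,4-epoxy-10-(phenylsulfonyl)-7,15-bis(triethylsilyloxy)-9,10-secocembra-8(19),11-diene | C=C(CBr)[C@H](O[Si](CC)(CC)CC)CC[C@@]1(C)O[C@@H]1C[C@@H](CC/C(C)=C/CS(=O)(=O)c1ccccc1)C(C)(C)O[Si](CC)(CC)CC | intermediate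
28 | (1R,3R,4R,7R,11E)-3,4-epoxy-10-(phenylsulfonyl)-7,15-bis(triethylsilyloxy)cembra-8(19),11-diene (C10 epimers) | C=C1CC(S(=O)(=O)c2ccccc2)/C=C(\C)CC[C@@H](C(C)(C)O[Si](CC)(CC)CC)C[C@H]2O[C@]2(C)CC[C@H]1O[Si](CC)(CC)CC | intermediate
29 | (1R,3R,4R,7R,11E)-3,4-epoxy-7,15-bis(triethylsilyloxy)cembra-8(19),11-diene | C=C1CC/C=C(\C)CC[C@@H](C(C)(C)O[Si](CC)(CC)CC)C[C@H]2O[C@]2(C)CC[C@H]1O[Si](CC)(CC)CC | intermediate
30 | (1R,3R,4R,7R,11E)-3,4-epoxycembra-8(19),11-diene-7,15-diol | C=C1CC/C=C(\C)CC[C@@H](C(C)(C)O)C[C@H]2O[C@]2(C)CC[C@H]1O | intermediate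
31 | (1R,3R,4R,7R,11E)-7-(tert-butyldimethylsilyloxy)-3,4-epoxycembra-8(19),11-dien-15-ol | C=C1CC/C=C(\C)CC[C@@H](C(C)(C)O)C[C@H]2O[C@]2(C)CC[C@H]1O[Si](C)(C)C(C)(C)C | intermediate
32 | (1R,3R,4S,7R,11E)-7-(tert-butyldimethylsilyloxy)-4,15-epoxycembra-8(19),11-dien-3-ol | C=C1CC/C=C(\C)CC[C@@H]2C[C@@H](O)[C@](C)(CC[C@H]1O[Si](C)(C)C(C)(C)C)OC2(C)C | intermediate
33 | (1R,3R,4S,7R,11E)-7-(tert-butyldimethylsilyloxy)-4,15-epoxycembra-8(19),11-dien-3-yl acetate | C=C1CC/C=C(\C)CC[C@@H]2C[C@@H](OC(C)=O)[C@](C)(CC[C@H]1O[Si](C)(C)C(C)(C)C)OC2(C)C | intermediate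
34 | (1R,3R,4S,7R,11E)-4,15-epoxy-7-hydroxycembra-8(19),11-dien-3-yl acetate (CNP0202897.1) | C=C1CC/C=C(\C)CC[C@@H]2C[C@@H](OC(C)=O)[C@](C)(CC[C@H]1O)OC2(C)C | target

Total step count: 23. Longest linear sequence: 22 steps (steps 1–7 and 9–23; step 8 prepares the C8–C9–C19 reagent).

Steps most likely to fail

1. Step 21. What may go wrong: the C15 hydroxyl opens the epoxide at C3 in the 5-exo mode (oxolane formation), or the protonated epoxide loses a proton to an allylic alcohol instead of closing the ring. Fallback, setting out from 31 and returning at 32: i-Pr3SiOTf and 2,6-lutidine in MeNO2 at 0 °C would activate the epoxide by O-silylation instead of protonation, a more cation-like opening known to steer trisubstituted epoxides with a nearby tertiary hydroxyl towards the oxane, and should give the C3 triisopropylsilyl ether of the bridged oxane F1. Bu4NF in THF at 50 °C would then remove both silyl groups to give the oxane 3,7-diol F2. t-BuMe2SiCl with imidazole should silylate the less hindered allylic C7 hydroxyl of F2 in preference to the C3 hydroxyl next to quaternary C4, which gives 32.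

2. Step 18. What may go wrong: hydride attack of LiBHEt3 on the epoxide competes with the palladium-catalysed C–S cleavage, or the C11=C12 alkene shifts or isomerises within the allylpalladium intermediate. Fallback, setting out from 28 and returning at 32: the ether bridge is closed before the sulfone is removed, so that no epoxide is present when the hydride is used. Bu4NF would convert 28 into the sulfonyl epoxy diol F3, and t-BuMe2SiCl with imidazole would give its C7 silyl ether F4. Camphorsulfonic acid in CH2Cl2 would close the oxane to the sulfonyl oxane alcohol F5, and PdCl2(dppp) with LiBHEt3 would then remove the sulfone from F5 to give 32.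

3. Step 17. What may go wrong: intermolecular alkylation (oligomer formation), and attack of the carbanion or the amide base on the epoxide during the slow ring closure. Fallback, setting out from 24 and returning at 28: the ring is closed before the epoxide exists. CBr4 and PPh3 would turn 24 into the allylic bromide F6, and LiN(SiMe3)2 under high dilution would cyclise it to the macrocyclic sulfonyl triene F7. Shi epoxidation of F7 would then give 28, since C11=C12 is still deactivated by the allylic sulfone and the face is set by the ketone catalyst.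

Further compounds
F1 | step 21 | (1R,3R,4S,7R,11E)-7-(tert-butyldimethylsilyloxy)-3-(triisopropylsilyloxy)-4,15-epoxycembra-8(19),11-diene | C=C1CC/C=C(\C)CC[C@@H]2C[C@@H](O[Si](C(C)C)(C(C)C)C(C)C)[C@](C)(CC[C@H]1O[Si](C)(C)C(C)(C)C)OC2(C)C
F2 | step 21 | (1R,3R,4S,7R,11E)-4,15-epoxycembra-8(19),11-diene-3,7-diol | C=C1CC/C=C(\C)CC[C@@H]2C[C@@H](O)[C@](C)(CC[C@H]1O)OC2(C)C
F3 | step 18 | (1R,3R,4R,7R,11E)-3,4-epoxy-10-(phenylsulfonyl)cembra-8(19),11-diene-7,15-diol (C10 epimers) | C=C1CC(S(=O)(=O)c2ccccc2)/C=C(\C)CC[C@@H](C(C)(C)O)C[C@H]2O[C@]2(C)CC[C@H]1O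
F4 | step 18 | (1R,3R,4R,7R,11E)-7-(tert-butyldimethylsilyloxy)-3,4-epoxy-10-(phenylsulfonyl)cembra-8(19),11-dien-15-ol (C10 epimers) | C=C1CC(S(=O)(=O)c2ccccc2)/C=C(\C)CC[C@@H](C(C)(C)O)C[C@H]2O[C@]2(C)CC[C@H]1O[Si](C)(C)C(C)(C)C
F5 | step 18 | (1R,3R,4S,7R,11E)-7-(tert-butyldimethylsilyloxy)-4,15-epoxy-10-(phenylsulfonyl)cembra-8(19),11-dien-3-ol (C10 epimers) | C=C1CC(S(=O)(=O)c2ccccc2)/C=C(\C)CC[C@@H]2C[C@@H](O)[C@](C)(CC[C@H]1O[Si](C)(C)C(C)(C)C)OC2(C)C
F6 | step 17 | (1R,7R,3E,11E)-9-bromo-10-(phenylsulfonyl)-7,15-bis(triethylsilyloxy)-9,10-secocembra-3,8(19),11-triene | C=C(CBr)[C@H](O[Si](CC)(CC)CC)CC/C(C)=C/C[C@@H](CC/C(C)=C/CS(=O)(=O)c1ccccc1)C(C)(C)O[Si](CC)(CC)CC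
F7 | step 17 | (1R,7R,3E,11E)-10-(phenylsulfonyl)-7,15-bis(triethylsilyloxy)cembra-3,8(19),11-triene (C10 epimers) | C=C1CC(S(=O)(=O)c2ccccc2)/C=C(\C)CC[C@@H](C(C)(C)O[Si](CC)(CC)CC)C/C=C(\C)CC[C@H]1O[Si](CC)(CC)CC
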